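**Plan**

- The target consists of two identical 2-hydroxy-5-methoxy-6-methyl-1,4-benzoquinone rings (ring A and ring B) joined at their C3 carbons by a saturated tether C1–C13. The tether has an odd number of carbons, so its midpoint is the atom C7 and not a bond, flanked by two identical six-carbon arms (C1–C6 and C8–C13). C7 can therefore come from C2 of 1,3-dithiane, used as a one-carbon linchpin that is alkylated twice.
- Retrosynthetic cuts, in order: both quinones back to MOM-protected 2-alkyl-4,6-dimethoxy-5-methylresorcinols; the two C–S bonds at C7; the C6–C7 and C7–C8 bonds; the aryl–C1 bond of each arm; finally the two phenolic C–O bonds, back to 2,6-dimethoxytoluene.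
- Forward: the arene is oxygenated (steps 1–3), the 6-iodohexyl arm is attached by ortho-lithiation (step 4), two arms are joined at the dithiane carbon (step 5), and the product is desulfurized, deprotected and oxidized (steps 6–8). Both six-membered rings come from the starting arene; no ring is closed.
- The target has no stereocentre and no stereogenic double bond, so no stereochemistry has to be set.

Key step: step 5

Remark on the chemistry: in each ring of the deprotected precursor, either phenol together with its para methoxy group gives the same 2-hydroxy-5-methoxyquinone on oxidation, so the two phenols need no differentiation. Compounds 1, 5 and 8 are taken to be commercially available.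

**Route**

Step 1
Reactants: 1 2,6-dimethoxytoluene
Product: 2 1,5-dibromo-2,4-dimethoxy-3-methylbenzene
Conditions: NBS (2.2 equiv), MeCN, rt then 50 °C
Reagents that add atoms: N-bromosuccinimide, O=C1CCC(=O)N1Br
Why: Electrophilic aromatic bromination is expected to go only at the two ring positions that are each ortho to one methoxy group and para to the other, and NBS in polar MeCN without a radical initiator should leave the benzylic methyl untouched.

Step 2
Reactants: 2 1,5-dibromo-2,4-dimethoxy-3-methylbenzene
Product: 3 4,6-dimethoxy-5-methylbenzene-1,3-diol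
Conditions: Pd2(dba)3 (2 mol%), t-BuXPhos (8 mol%), KOH (6 equiv), 1,4-dioxane/H2O 1:1, 100 °C, Ar; then aq. HCl to pH 3
Reagents that add atoms: potassium hydroxide, [K+].[OH-]
Why: Palladium-catalysed hydroxylation of aryl bromides with hydroxide (Buchwald–Hartwig-type C–O coupling on zerovalent palladium with a bulky biarylphosphine) should replace both bromides, since the phenoxide formed first sits meta to the second C–Br bond and does not deactivate it, and excess KOH disfavours diaryl ether formation.

Step 3
Reactants: 3 4,6-dimethoxy-5-methylbenzene-1,3-diol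
Product: 4 1,5-bis(methoxymethoxy)-2,4-dimethoxy-3-methylbenzene
Conditions: MOMCl (3 equiv), i-Pr2NEt (4 equiv), CH2Cl2, 0 °C to rt, Ar
Reagents that add atoms: chloromethyl methyl ether, COCCl
Why: O-Alkylation of both phenols with the reactive α-chloro ether under amine base (Williamson-type acetal formation) should be fast, and it installs the two groups that direct the following lithiation.

Step 4
Reactants: 4 1,5-bis(methoxymethoxy)-2,4-dimethoxy-3-methylbenzene; 5 1,6-diiodohexane
Product: 7 1-(6-iodohexyl)-2,6-bis(methoxymethoxy)-3,5-dimethoxy-4-methylbenzene, via aryllithium 6 (not isolated)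
Conditions: n-C4H9Li (1.1 equiv), THF, 0 °C, 1 h; then cannulated into 5 (4 equiv), THF, −78 °C to rt
Reagents that add atoms: none
Why: Directed ortho metalation should occur at the only ring hydrogen, which lies between two lithium-coordinating OMOM groups, and inverse addition of the aryllithium to a fourfold excess of the primary diiodide should favour a single SN2 displacement over twofold arylation.

Step 5
Reactants: 8 1,3-dithiane; 7 1-(6-iodohexyl)-2,6-bis(methoxymethoxy)-3,5-dimethoxy-4-methylbenzene (two equivalents)
Product: 12 2,2-bis{6-[2,6-bis(methoxymethoxy)-3,5-dimethoxy-4-methylphenyl]hexyl}-1,3-dithiane, via 2-lithio-1,3-dithiane 9 (not isolated), via monoalkylated dithiane 10 (not isolated), via lithiated monoalkyl dithiane 11 (not isolated)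
Conditions: 8 (1.0 equiv), n-C4H9Li (1.0 equiv), THF, −30 °C, 2 h; 7 (1.0 equiv), −30 to 0 °C; n-C4H9Li (1.05 equiv), −30 to −20 °C, 3 h; 7 (1.0 equiv), −20 °C to rt
Reagents that add atoms: none
Why: n-C4H9Li removes the sulfur-stabilised C2 proton of 8, and the resulting carbanion 9 displaces iodide from the primary carbon of 7 by SN2 to form the C6–C7 bond; a second deprotonation of 10 at the same carbon and a second SN2 displacement on another molecule of 7 form the C7–C8 bond, so the dithiane carbon becomes C7 of the tether. The closest known reaction type is the Corey–Seebach sequential dialkylation of 1,3-dithiane with primary alkyl iodides, an acyl-anion (umpolung) linchpin coupling. No ring is closed and no stereocentre arises, because the two groups placed on C7 are identical. The step needs chemoselectivity only: clean monoalkylation, then complete second metalation at C2 of 10 and nowhere else. This is secured because the arene of 7 is hexasubstituted and carries no ring hydrogen, its ether and acetal groups are inert to dithianyl anions, and the electrophilic carbon is primary, unbranched and six carbons from the ring, which favours SN2 over E2. Stepwise stoichiometric addition of base and iodide at −30 to −20 °C keeps free n-C4H9Li away from 7.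

Step 6
Reactants: 12 2,2-bis{6-[2,6-bis(methoxymethoxy)-3,5-dimethoxy-4-methylphenyl]hexyl}-1,3-dithiane
Product: 13 1,13-bis[2,6-bis(methoxymethoxy)-3,5-dimethoxy-4-methylphenyl]tridecane
Conditions: Raney nickel (Ni, W-2 grade, excess), EtOH, reflux
Reagents that add atoms: none
Why: Hydrogenolysis of both C–S bonds on hydrogen-loaded Raney nickel (Mozingo reduction) should turn the dithioketal carbon into the C7 methylene, while aryl methyl ethers and MOM acetals are inert to these conditions.

Step 7
Reactants: 13 1,13-bis[2,6-bis(methoxymethoxy)-3,5-dimethoxy-4-methylphenyl]tridecane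
Product: 14 2,2'-(tridecane-1,13-diyl)bis(4,6-dimethoxy-5-methylbenzene-1,3-diol)
Conditions: HCl (3 M in MeOH), MeOH/THF, 40 °C, Ar; crude product used directly
Reagents that add atoms: none
Why: Acid-catalysed acetal exchange with methanol should cleave all four MOM ethers while the aryl methyl ethers survive, and working under argon limits premature air oxidation of the electron-rich tetraphenol.

Step 8
Reactants: 14 2,2'-(tridecane-1,13-diyl)bis(4,6-dimethoxy-5-methylbenzene-1,3-diol)
Product: 15 3,3'-(tridecane-1,13-diyl)bis(2-hydroxy-5-methoxy-6-methylcyclohexa-2,5-diene-1,4-dione), the target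
Conditions: (NH4)2Ce(NO3)6 (4.4 equiv), MeCN/H2O 2:1, 0 °C
Reagents that add atoms: water, O
Why: Oxidative demethylation of a 4-methoxyphenol by tetravalent cerium (two-electron oxidation, water adds at the methoxy-bearing para carbon, methanol leaves) should give the para-quinone in each ring, and the ring symmetry means either phenol leads to the same hydroxyquinone with OH next to the tether and OMe next to the methyl.

**Compound list**

1 | 2,6-dimethoxytoluene | Cc1c(OC)cccc1OC | starting material
2 | 1,5-dibromo-2,4-dimethoxy-3-methylbenzene | Cc1c(OC)c(Br)cc(Br)c1OC | intermediate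
3 | 4,6-dimethoxy-5-methylbenzene-1,3-diol | Cc1c(OC)c(O)cc(O)c1OC | intermediate
4 | 1,5-bis(methoxymethoxy)-2,4-dimethoxy-3-methylbenzene | Cc1c(OC)c(OCOC)cc(OCOC)c1OC | intermediate
5 | 1,6-diiodohexane | ICCCCCCI | starting material
6 | [2,6-bis(methoxymethoxy)-3,5-dimethoxy-4-methylphenyl]lithium | [Li]c1c(OCOC)c(OC)c(C)c(OC)c1OCOC | intermediate
7 | 1-(6-iodohexyl)-2,6-bis(methoxymethoxy)-3,5-dimethoxy-4-methylbenzene | COCOc1c(CCCCCCI)c(OCOC)c(OC)c(C)c1OC | intermediate
8 | 1,3-dithiane | C1CSCSC1 | starting material
9 | 2-lithio-1,3-dithiane | [Li]C1SCCCS1 | intermediate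
10 | 2-{6-[2,6-bis(methoxymethoxy)-3,5-dimethoxy-4-methylphenyl]hexyl}-1,3-dithiane | COCOc1c(CCCCCCC2SCCCS2)c(OCOC)c(OC)c(C)c1OC | intermediate
11 | 2-lithio-2-{6-[2,6-bis(methoxymethoxy)-3,5-dimethoxy-4-methylphenyl]hexyl}-1,3-dithiane | COCOc1c(CCCCCCC2([Li])SCCCS2)c(OCOC)c(OC)c(C)c1OC | intermediate
12 | 2,2-bis{6-[2,6-bis(methoxymethoxy)-3,5-dimethoxy-4-methylphenyl]hexyl}-1,3-dithiane | COCOc1c(CCCCCCC2(CCCCCCc3c(OCOC)c(OC)c(C)c(OC)c3OCOC)SCCCS2)c(OCOC)c(OC)c(C)c1OC | intermediate
13 | 1,13-bis[2,6-bis(methoxymethoxy)-3,5-dimethoxy-4-methylphenyl]tridecane | COCOc1c(CCCCCCCCCCCCCc2c(OCOC)c(OC)c(C)c(OC)c2OCOC)c(OCOC)c(OC)c(C)c1OC | intermediate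
14 | 2,2'-(tridecane-1,13-diyl)bis(4,6-dimethoxy-5-methylbenzene-1,3-diol) | Oc1c(CCCCCCCCCCCCCc2c(O)c(OC)c(C)c(OC)c2O)c(O)c(OC)c(C)c1OC | intermediate
15 | 3,3'-(tridecane-1,13-diyl)bis(2-hydroxy-5-methoxy-6-methylcyclohexa-2,5-diene-1,4-dione) | COC1=C(C)C(=O)C(O)=C(CCCCCCCCCCCCCC2=C(O)C(=O)C(C)=C(OC)C2=O)C1=O | target

**Count and risks**

Total step count: 8. Longest linear sequence: 8 steps (1 to 15).

Steps most likely to fail:

Step 4. The aryllithium 6 is flanked by two alkoxy groups and must displace a primary iodide. Halogen–lithium exchange with the diiodide, E2 elimination and twofold arylation of the diiodide could all erode the monoalkylation. The fallback replaces the SN2 alkylation by a cross-coupling; it sets out from 4 and returns at 7. Lithiation of 4 as before and quenching of 6 with iodine should give 1-iodo-2,6-bis(methoxymethoxy)-3,5-dimethoxy-4-methylbenzene F2. Separately, 6-chloro-1-hexene is hydroborated with 9-BBN in THF to 9-(6-chlorohexyl)-9-borabicyclo[3.3.1]nonane F3. A B-alkyl Suzuki–Miyaura coupling of F2 with F3 (Pd(OAc)2, SPhos, K3PO4, THF/H2O, 60 °C) should give 1-(6-chlorohexyl)-2,6-bis(methoxymethoxy)-3,5-dimethoxy-4-methylbenzene F4, the alkyl chloride being inert to the catalyst. Finkelstein exchange (NaI, 2-butanone, reflux) then converts F4 into 7.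

Step 2. The twofold C–O coupling may stall after the first hydroxylation, the intermediate phenoxide may couple with remaining aryl bromide to give diaryl ethers, and the electron-rich dianion may be oxidized by air during work-up. The fallback separates C–B bond formation from oxidation; it sets out from 2 and returns at 3. Twofold Miyaura borylation (bis(pinacolato)diboron, PdCl2(dppf), KOAc, 1,4-dioxane, 90 °C) should give 2,2'-(4,6-dimethoxy-5-methyl-1,3-phenylene)bis(4,4,5,5-tetramethyl-1,3,2-dioxaborolane) F1. Oxidation of F1 with H2O2/NaOH in THF at 0 °C, followed by acidic work-up under argon, should give 3.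

Step 8. Oxidation of the free tetraphenol may be accompanied by oxidative coupling or over-oxidation of the very electron-rich rings, or may stop with only one ring at the quinone level. The fallback oxidizes before deprotection, so that no free phenol meets the oxidant; it sets out from 13 and returns at 15. Treatment of 13 with (NH4)2Ce(NO3)6 in MeCN/H2O at 0 °C should oxidatively dealkylate one para OMOM/OMe pair in each ring (both pairs of a ring are equivalent), giving 3,3'-(tridecane-1,13-diyl)bis[5-methoxy-2-(methoxymethoxy)-6-methylcyclohexa-2,5-diene-1,4-dione] F5. The remaining vinylogous acetals of F5 are then cleaved with 2 M aqueous HCl in THF at rt to give 15. Aqueous acid is chosen over methanolic acid so that the hydroxyquinone is not converted into its methyl ether.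

**Further compounds**

F1 | step 2 | 2,2'-(4,6-dimethoxy-5-methyl-1,3-phenylene)bis(4,4,5,5-tetramethyl-1,3,2-dioxaborolane) | Cc1c(OC)c(B2OC(C)(C)C(C)(C)O2)cc(B3OC(C)(C)C(C)(C)O3)c1OC
F2 | step 4 | 1-iodo-2,6-bis(methoxymethoxy)-3,5-dimethoxy-4-methylbenzene | COCOc1c(I)c(OCOC)c(OC)c(C)c1OC
F3 | step 4 | 9-(6-chlorohexyl)-9-borabicyclo[3.3.1]nonane | ClCCCCCCB1C2CCCC1CCC2
F4 | step 4 | 1-(6-chlorohexyl)-2,6-bis(methoxymethoxy)-3,5-dimethoxy-4-methylbenzene | COCOc1c(CCCCCCCl)c(OCOC)c(OC)c(C)c1OC
F5 | step 8 | 3,3'-(tridecane-1,13-diyl)bis[5-methoxy-2-(methoxymethoxy)-6-methylcyclohexa-2,5-diene-1,4-dione] | COCOC1=C(CCCCCCCCCCCCCC2=C(OCOC)C(=O)C(C)=C(OC)C2=O)C(=O)C(OC)=C(C)C1=O
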